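**Retrosynthetic overview**
- Last operations: acetylation of the C15 hydroxyl and removal of a 14,15-acetonide. The key disconnection is the C12–C13 bond: a C12 Grignard reagent adds to an (S)-glycerate-derived methyl ketone, and the purchased C14 centre sets C13 through a magnesium chelate.
- No ring is formed. Rings A and B, with C5, C9 and C10, are taken intact from (+)-sclareolide 1. Its lactone ring is opened by reduction and the C8 carbinol is dehydrated to the exocyclic alkene.
- C14 and C15 come from methyl (S)-2,2-dimethyl-1,3-dioxolane-4-carboxylate 2 (L-serine pool). Its dioxolane is carried through and removed at the end.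

Assumption: the SMILES is read as (13S,14S)-15-acetoxylabd-8(17)-ene-13,14-diol of the normal (5S,9S,10S) labdane series; labdane numbering is used for positions.

**Step 1**
Reactants: 1 (+)-sclareolide
Product: 3 13,14,15,16-tetranorlabdane-8α,12-diol [(1R,2R,4aS,8aS)-1-(2-hydroxyethyl)-2,5,5,8a-tetramethyldecahydronaphthalen-2-ol]
Conditions: LiAlH4, THF, 0 °C to rt; then H2O
Reagents that add atoms: none
Why: Hydride reduction of the lactone (ester reduction) opens it to the 8,12-diol; C5, C8, C9 and C10 are untouched and come from 1.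

**Step 2**
Reactants: 3 13,14,15,16-tetranorlabdane-8α,12-diol
Product: 4 12-acetoxy-13,14,15,16-tetranorlabdan-8α-ol
Conditions: Ac2O, pyridine, DMAP (cat.), CH2Cl2, 0 °C
Reagents that add atoms: acetic anhydride, CC(=O)OC(C)=O
Why: Selective O-acylation of the unhindered primary hydroxyl; the hindered tertiary C8 hydroxyl does not react at 0 °C.

**Step 3**
Reactants: 4 12-acetoxy-13,14,15,16-tetranorlabdan-8α-ol
Product: 5 12-acetoxy-13,14,15,16-tetranorlabd-8(17)-ene [2-[(1S,4aS,8aS)-5,5,8a-trimethyl-2-methylidenedecahydronaphthalen-1-yl]ethyl acetate]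
Conditions: SOCl2, pyridine, CH2Cl2, −78 °C
Reagents that add atoms: none
Why: Kinetic E2-type dehydration of the equatorial tertiary alcohol: only the C17 methyl hydrogens can lie anti to the equatorial leaving group, so the exocyclic 8(17)-alkene is the main product (minor ring-alkene isomers are removed on AgNO3-impregnated silica) and C9 is not epimerised.

**Step 4**
Reactants: 5 12-acetoxy-13,14,15,16-tetranorlabd-8(17)-ene
Product: 6 13,14,15,16-tetranorlabd-8(17)-en-12-ol
Conditions: K2CO3 (cat.), MeOH, rt
Reagents that add atoms: none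
Why: Base-catalysed transesterification (methanolysis) removes the acetate without affecting the alkene.

**Step 5**
Reactants: 6 13,14,15,16-tetranorlabd-8(17)-en-12-ol
Product: 7 12-bromo-13,14,15,16-tetranorlabd-8(17)-ene [(1S,4aS,8aS)-1-(2-bromoethyl)-5,5,8a-trimethyl-2-methylidenedecahydronaphthalene]
Conditions: CBr4, PPh3, CH2Cl2, 0 °C
Reagents that add atoms: carbon tetrabromide, BrC(Br)(Br)Br
Why: Appel reaction: neutral activation of the primary alcohol and SN2 displacement by bromide, which leaves the acid-sensitive exocyclic alkene and C9 intact.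

**Step 6**
Reactants: 2 methyl (S)-2,2-dimethyl-1,3-dioxolane-4-carboxylate
Product: 9 1-[(4S)-2,2-dimethyl-1,3-dioxolan-4-yl]ethan-1-one, via Weinreb amide 8 (not isolated)
Conditions: MeNH(OMe)·HCl, i-PrMgCl, THF, −20 °C; then MeMgBr, 0 °C; then H2O
Reagents that add atoms: methylmagnesium bromide, C[Mg]Br
Why: One-pot Weinreb ketone synthesis: aminolysis of the ester by the magnesium amide gives the N-methoxy-N-methylamide, which takes up exactly one methyl and releases the ketone only on quench, so the purchased C14 centre is never exposed to base as a ketone.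

**Step 7**
Reactants: 7 12-bromo-13,14,15,16-tetranorlabd-8(17)-ene; 9 1-[(4S)-2,2-dimethyl-1,3-dioxolan-4-yl]ethan-1-one
Product: 11 (13S,14S)-14,15-O-isopropylidenelabd-8(17)-ene-13,14,15-triol [(2S)-2-[(4S)-2,2-dimethyl-1,3-dioxolan-4-yl]-4-[(1S,4aS,8aS)-5,5,8a-trimethyl-2-methylidenedecahydronaphthalen-1-yl]butan-2-ol], via Grignard reagent 10 (not isolated)
Conditions: Mg, Et2O, 35 °C; then 9, Et2O–CH2Cl2, −78 °C; then H2O
Reagents that add atoms: none
Why: Chelation-controlled Grignard addition (Cram cyclic model): magnesium bridges the ketone oxygen and the α-oxygen of the dioxolane, and the alkyl group adds to the face carrying the C14 hydrogen, which sets C13 as S under control of the purchased C14 centre (the dr is predicted from the model, not known for this pair; the minor C13 epimer is removed by chromatography).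

**Step 8**
Reactants: 11 (13S,14S)-14,15-O-isopropylidenelabd-8(17)-ene-13,14,15-triol
Product: 12 (13S,14S)-labd-8(17)-ene-13,14,15-triol
Conditions: AcOH–H2O (4:1), 40 °C
Reagents that add atoms: none
Why: Mild acid-catalysed acetal hydrolysis frees the 14,15-diol; the exocyclic alkene and the tertiary carbinol should tolerate this acidity.

**Step 9**
Reactants: 12 (13S,14S)-labd-8(17)-ene-13,14,15-triol
Product: 13 (13S,14S)-15-acetoxylabd-8(17)-ene-13,14-diol [(2S,3S)-2,3-dihydroxy-3-methyl-5-[(1S,4aS,8aS)-5,5,8a-trimethyl-2-methylidenedecahydronaphthalen-1-yl]pentyl acetate]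
Conditions: AcCl (1.05 equiv), 2,4,6-collidine, CH2Cl2, −78 °C
Reagents that add atoms: acetyl chloride, CC(Cl)=O
Why: Kinetically selective acylation of the primary hydroxyl in the presence of the secondary and tertiary hydroxyls gives the 15-acetate; no stereocentre is touched.

**Compound list**
1 | (+)-sclareolide | C[C@@]12CC[C@H]3C(C)(C)CCC[C@]3(C)[C@H]1CC(=O)O2 | starting material
2 | methyl (S)-2,2-dimethyl-1,3-dioxolane-4-carboxylate | COC(=O)[C@@H]1COC(C)(C)O1 | starting material
3 | 13,14,15,16-tetranorlabdane-8α,12-diol | C[C@@]1(O)CC[C@H]2C(C)(C)CCC[C@]2(C)[C@H]1CCO | intermediate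
4 | 12-acetoxy-13,14,15,16-tetranorlabdan-8α-ol | C[C@@]1(O)CC[C@H]2C(C)(C)CCC[C@]2(C)[C@H]1CCOC(C)=O | intermediate
5 | 12-acetoxy-13,14,15,16-tetranorlabd-8(17)-ene | C=C1CC[C@H]2C(C)(C)CCC[C@]2(C)[C@H]1CCOC(C)=O | intermediate
6 | 13,14,15,16-tetranorlabd-8(17)-en-12-ol | C=C1CC[C@H]2C(C)(C)CCC[C@]2(C)[C@H]1CCO | intermediate
7 | 12-bromo-13,14,15,16-tetranorlabd-8(17)-ene | C=C1CC[C@H]2C(C)(C)CCC[C@]2(C)[C@H]1CCBr | intermediate
8 | (4S)-N-methoxy-N,2,2-trimethyl-1,3-dioxolane-4-carboxamide (Weinreb amide) | CON(C)C(=O)[C@@H]1COC(C)(C)O1 | intermediate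
9 | 1-[(4S)-2,2-dimethyl-1,3-dioxolan-4-yl]ethan-1-one | CC(=O)[C@@H]1COC(C)(C)O1 | intermediate
10 | (13,14,15,16-tetranorlabd-8(17)-en-12-yl)magnesium bromide (Grignard reagent) | C=C1CC[C@H]2C(C)(C)CCC[C@]2(C)[C@H]1CC[Mg]Br | intermediate
11 | (13S,14S)-14,15-O-isopropylidenelabd-8(17)-ene-13,14,15-triol | C=C1CC[C@H]2C(C)(C)CCC[C@]2(C)[C@H]1CC[C@](C)(O)[C@@H]1COC(C)(C)O1 | intermediate
12 | (13S,14S)-labd-8(17)-ene-13,14,15-triol | C=C1CC[C@H]2C(C)(C)CCC[C@]2(C)[C@H]1CC[C@](C)(O)[C@@H](O)CO | intermediate
13 | (13S,14S)-15-acetoxylabd-8(17)-ene-13,14-diol (CNP0198975.1) | C=C1CC[C@H]2C(C)(C)CCC[C@]2(C)[C@H]1CC[C@](C)(O)[C@@H](O)COC(C)=O | target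

**Totals**
Total step count: 9. Longest linear sequence: 8 (steps 1–5, 7, 8, 9 from 1).

**Steps most likely to fail, with fallbacks**

Step 7 (Grignard formation and facial selectivity at C13). The fallback sets out from bromide 7 (as its Grignard reagent 10) and from Weinreb amide 8, this time isolated after the first stage of step 6. Reagent 10 is acylated by 8 to give the ketone 1-[(4S)-2,2-dimethyl-1,3-dioxolan-4-yl]-3-[(1S,4aS,8aS)-5,5,8a-trimethyl-2-methylidenedecahydronaphthalen-1-yl]propan-1-one F2. Methyl is then delivered with the non-chelating reagent MeTi(OiPr)3 (CH2Cl2, 0 °C to rt; MeLi in THF at −78 °C as the alternative). Felkin–Anh attack anti to the C14–O bond gives the same 13S carbinol, and the route is rejoined at 11. Because the alkyl and methyl groups change roles, the chelate model in step 7 and the Felkin–Anh model here predict the same C13 configuration, so weak chelation in step 7 is answered by this sequence.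

Step 3 (regioselectivity of the dehydration). The fallback sets out from 4. The tertiary hydroxyl is acetylated as well (AcCl, N,N-dimethylaniline, 40 °C) to give 8α,12-diacetoxy-13,14,15,16-tetranorlabdane F1. The tertiary acetate is then removed by brief gas-phase thermolysis at about 400 °C. This unimolecular syn-elimination through a six-membered transition state has three methyl hydrogens available against single ring hydrogens, and the primary acetate survives at this temperature. The route is rejoined at 5; ring-alkene isomers, if any, are removed as in the main step.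

Step 9 (mono-acetylation of the triol). The fallback sets out from 12. Heating with Bu2SnO in toluene with removal of water gives the 14,15-O-dibutylstannylene acetal of (13S,14S)-labd-8(17)-ene-13,14,15-triol F3. AcCl (1.0 equiv, CH2Cl2, 0 °C) acylates this tin acetal at the primary oxygen only, and aqueous work-up releases the C14 hydroxyl. The route is rejoined at 13.

**Further compounds**
F1 | step 3 | 8α,12-diacetoxy-13,14,15,16-tetranorlabdane | C[C@@]1(OC(C)=O)CC[C@H]2C(C)(C)CCC[C@]2(C)[C@H]1CCOC(C)=O
F2 | step 7 | 1-[(4S)-2,2-dimethyl-1,3-dioxolan-4-yl]-3-[(1S,4aS,8aS)-5,5,8a-trimethyl-2-methylidenedecahydronaphthalen-1-yl]propan-1-one | C=C1CC[C@H]2C(C)(C)CCC[C@]2(C)[C@H]1CCC(=O)[C@@H]1COC(C)(C)O1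
F3 | step 9 | 14,15-O-dibutylstannylene acetal of (13S,14S)-labd-8(17)-ene-13,14,15-triol | C=C1CC[C@H]2C(C)(C)CCC[C@]2(C)[C@H]1CC[C@](C)(O)[C@@H]1CO[Sn](CCCC)(CCCC)O1
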